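**Compound numbers used throughout:** 1 eugenol; 2 its 6‑bromo derivative; 3 bromoacetic acid; 4 the aryloxyacetic acid; 5 (S)‑4‑benzyl‑2‑oxazolidinone; 6 mixed pivalic anhydride of 4 (not isolated); 7 the N‑(aryloxyacetyl)oxazolidinone; 8 syringaldehyde; 9 its MOM ether; 10 Z‑dibutylboron enolate of 7 (not isolated); 11 boron aldolate (not isolated); 12 syn aldol adduct; 13 1,3‑diol; 14 primary tosylate; 15 threo 2‑aryloxy‑1‑arylpropan‑1‑ol; 16 MOM ether of the target; 17 target.

## Analysis of the target

The target 17 is a 2,3‑dihydro‑1,4‑benzodioxine. Ring A, a benzene ring with a methoxy group at C5 and an allyl group at C7, is fused to the six‑membered dioxane ring B, which carries ring C (4‑hydroxy‑3,5‑dimethoxyphenyl) on C2 and a methyl group on C3. C2 and C3 are the only stereocentres; both are R, and the aryl and methyl groups are trans, so relative and absolute configuration both have to be controlled. The two ring oxygens are not equivalent: O4 sits on C4a next to the methoxy‑bearing C5 and is bonded to C3, while O1 sits on C8a and is bonded to the benzylic C2. A route that cannot tell them apart gives the regioisomer. The sensitive groups are the terminal allyl group (lost on hydrogenation, attacked by electrophilic halogen, moved into conjugation by strong base), the benzylic C2–O1 bond para to a phenolic oxygen (ionisable in acid, opened through a quinone methide in base once the phenol is free), and three electron‑rich arenes. The difficulty is therefore the pair of adjacent oxygen‑bearing stereocentres, the O1/O4 regiochemistry, and keeping the allyl group intact. The plan rests on the C2–C3 unit: two neighbouring carbons with one oxygen each, ring C on C2 and O4 of ring A on C3. If the C3 methyl group is read as a reduced carboxyl carbon, C3 is the α‑carbon of an aryloxyacetic acid whose ether oxygen is already O4, and C2 is the carbinol carbon of its aldol with an aromatic aldehyde.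

## Retrosynthetic reasoning

**17 from 16 (O–H protection).** The free phenol of ring C is para to C2. In the basic and organometallic steps it would be deprotonated and could open ring B through a quinone methide. It is therefore carried as the methoxymethyl acetal 16, which survives base, hydride and copper catalysis and is removed last by mild acid that leaves the allyl group alone.

**16 from 15 (O1–C8a).** Ring B has four C–O bonds. The two alkyl C–O bonds sit on stereocentres, and closing either by substitution would put C2 or C3 at risk. O4–C4a is already present in the ring A building block 1. That leaves the aryl bond O1–C8a, whose formation touches neither stereocentre. C8a is marked in advance by a bromine ortho to the hydroxyl of 1 (compound 2), so the regiochemistry of ring A is decided before any stereocentre exists. The forward reaction has to join the secondary alkoxide of 15 to the brominated carbon under copper catalysis, closing a six‑membered ring with retention at C2.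

**15 from 14, 13 and 12 (the methyl group).** The C3 methyl group is traced back to a carboxyl carbon. Hydride displaces the primary sulfonate of 14, which comes from selective sulfonylation of diol 13, which comes from reductive removal of the auxiliary from imide 12. The deoxygenation must come before ring closure, because the primary hydroxyl of 13 could also reach C8a through a six‑membered ring and give a constitutional isomer.

**12 from 7 and 9 (C2–C3).** This is the only C–C bond between the two stereocentres. Cutting it divides the molecule into two halves of similar size, each derived from a cheap phenol, and lets both stereocentres be made in one event. In the forward direction the Z‑boron enolate 10 of imide 7 adds to aldehyde 9 through the aldolate 11 to give the syn adduct 12. The syn (threo) relationship is the one that ring closure with retention at both carbons turns into the trans ring, and the (4S) auxiliary gives the (2R,3R) series.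

**7 from 4 and 5; 4 from 2 and 3; 2 from 1; 9 from 8.** The imide 7 is an N‑acylation of auxiliary 5 by acid 4 through the mixed anhydride 6. Acid 4 is the ether of phenol 2 with 3. Phenol 2 is 1 brominated at its only free position ortho to the hydroxyl. Aldehyde 9 is 8 with its phenol protected. All four starting materials (1, 3, 5, 8) are commercial.

## Alternatives that were turned down

**Alternative 1:** Ring B is cut at O4–C4a and O1–C2. In the forward key step Rh2(OAc)4 would decompose the o‑quinone diazide A1 to a carbene at C4a, the oxygen of the cis‑epoxide A2 would add to it, and the neighbouring phenoxide oxygen would then attack the benzylic carbon as its C–O bond breaks, giving the benzodioxane A3.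
- For: two C–O bonds and ring B form in one step, and both stereocentres would come from one catalytic asymmetric epoxidation without an auxiliary. On convergence and atom economy it is stronger than the chosen route.
- Against: oxonium ylides from epoxides readily collapse by oxygen transfer (alkene plus carbonyl) instead of ring expansion. The benzylic carbon carries a very electron‑rich aryl group, so the substitution is likely to gain ionic character, and the trans ring requires clean inversion there. A1 needs its diazo carbon between the carbonyl and the methoxy‑bearing carbon, a contiguous 1,2,3‑pattern that 1 does not provide. The allyl group cannot be present (the carbene would cyclopropanate it), so a bromine stands in and cross‑coupling plus ester removal follow.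
- Comparison: the chosen strategy spends more steps on the C2–C3 unit, but every bond is made by a reaction whose outcome is predictable, and the O1/O4 assignment is fixed by the structure of 2.

**Alternative 2:** The two C–H bonds at C2 and C3 are cut, leading back to the flat 1,4‑benzodioxin A4. Hydrogenation with a chiral bisphosphine complex made from [Rh(cod)2]BF4 or [Ir(cod)Cl]2 would add both hydrogens to one face and give the cis compound A5, after which C2 would have to be epimerised.
- For: enantiocontrol is catalytic, and the non‑epimerisable C3 is set by the catalyst. On atom economy it is stronger than an auxiliary route.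
- Against: the C2=C3 bond is tetrasubstituted, flanked by two ether oxygens and has no directing group, one of the least tractable substrate classes for asymmetric hydrogenation. The aryl bromide is exposed to hydrogenolysis. The allyl group must again be installed afterwards. Syn addition gives the wrong relative configuration by design, so a thermodynamic correction through ionisation of the benzylic C2–O1 bond is needed, with ring opening as a side path.
- Comparison: the chosen strategy sets the threo relationship directly and needs no correction step.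

**Alternative 3:** This cuts the same O1–C8a bond as the chosen ring closure but forms it through an aryne. Lithium 2,2,6,6‑tetramethylpiperidide would deprotonate the alcohol A6 at the ring position between the ether oxygen and the bromine, LiBr would be lost, and the C2 alkoxide would add to C8a to give the silyl ether A7.
- For: the closure needs no transition metal, the allyl group is already in place, and only desilylation follows. In step count after the stereocentres are set it equals the chosen route.
- Against: it does not solve the stereochemical problem, since A6 needs the same two stereocentres from elsewhere. The strong amide base can remove the doubly activated benzylic‑allylic protons and move the double bond into conjugation. An aryne with an oxygen on the neighbouring carbon is polarised for attack at the distal carbon C8, so the tether has to override the electronic preference while the amide competes as nucleophile. The bromine must sit para to the methoxy group, not ortho to the hydroxyl where 1 brominates naturally.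
- Comparison: the chosen closure puts the halogen on the very carbon that is bonded and runs under carbonate base, which removes the regiochemical and isomerisation risks at the cost of a copper catalyst.

Key step: step 5

**Remarks.** Positions are those of 2,3‑dihydro‑1,4‑benzodioxine (O1, C2, C3, O4, C4a, C5 to C8, C8a). Ring A is the fused benzene ring, ring B the dioxane ring, ring C the aryl group on C2. Ethyl (S)‑lactate and 4‑bromo‑2,6‑dimethoxyphenol, used only in a fallback, are assumed to be commercial.

## Route

Step 1
Reactants: 1 eugenol (4‑allyl‑2‑methoxyphenol)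
Product: 2 4‑allyl‑2‑bromo‑6‑methoxyphenol
Conditions: NBS (1.0 equiv), i‑Pr2NH (10 mol%), CH2Cl2, 0 °C, dark
Reagents that add atoms: N‑bromosuccinimide, O=C1CCC(=O)N1Br
Why: Amine‑mediated electrophilic aromatic bromination delivers bromine ortho to a free phenol; the para position is blocked by the allyl group, so only the position that becomes C8a is open. At 0 °C in the dark and without a protic nucleophile the phenol ring should react before the isolated terminal alkene.

Step 2
Reactants: 2 4‑allyl‑2‑bromo‑6‑methoxyphenol; 3 bromoacetic acid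
Product: 4 2‑(4‑allyl‑2‑bromo‑6‑methoxyphenoxy)acetic acid
Conditions: NaH (2.2 equiv), THF–DMF, 0 to 60 °C; then 1 M HCl
Reagents that add atoms: none
Why: Williamson ether synthesis: the sodium phenoxide displaces bromide from sodium bromoacetate by SN2 at an unhindered primary carbon, which tolerates the two ortho substituents. Acidification should give the free acid, and the phenol oxygen is now fixed as the future O4.

Step 3
Reactants: 4 2‑(4‑allyl‑2‑bromo‑6‑methoxyphenoxy)acetic acid; 5 (S)‑4‑benzyl‑2‑oxazolidinone
Product: 7 (4S)‑3‑[2‑(4‑allyl‑2‑bromo‑6‑methoxyphenoxy)acetyl]‑4‑benzyl‑1,3‑oxazolidin‑2‑one, via mixed pivalic anhydride 6 (not isolated)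
Conditions: PivCl, Et3N, THF, −20 °C; then 5, LiCl, −20 °C to rt
Reagents that add atoms: pivaloyl chloride, CC(C)(C)C(=O)Cl (its acyl group is present only in intermediate 6 and leaves as pivalic acid)
Why: N‑acylation of an oxazolidinone through a mixed anhydride; the oxazolidinone attacks the less hindered aryloxyacetyl carbonyl of 6. Activation by LiCl and Et3N avoids alkyllithium, so the aryl bromide is not exchanged.

Step 4
Reactants: 8 syringaldehyde (4‑hydroxy‑3,5‑dimethoxybenzaldehyde)
Product: 9 3,5‑dimethoxy‑4‑(methoxymethoxy)benzaldehyde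
Conditions: MOMCl, i‑Pr2NEt, CH2Cl2, 0 °C to rt
Reagents that add atoms: chloromethyl methyl ether, COCCl
Why: O‑alkylation of the phenoxide to the methoxymethyl acetal. The acetal is stable to the boron enolate, hydrides, carbonate base and copper catalysis used later, and is cleaved by dilute acid at the end.

Step 5
Reactants: 7 (4S)‑3‑[2‑(4‑allyl‑2‑bromo‑6‑methoxyphenoxy)acetyl]‑4‑benzyl‑1,3‑oxazolidin‑2‑one; 9 3,5‑dimethoxy‑4‑(methoxymethoxy)benzaldehyde
Product: 12 (4S)‑3‑[(2S,3R)‑2‑(4‑allyl‑2‑bromo‑6‑methoxyphenoxy)‑3‑[3,5‑dimethoxy‑4‑(methoxymethoxy)phenyl]‑3‑hydroxypropanoyl]‑4‑benzyl‑1,3‑oxazolidin‑2‑one, via Z‑dibutylboron enolate 10 (not isolated), via dibutylboron aldolate 11 (not isolated)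
Conditions: Bu2BOTf (1.15 equiv), i‑Pr2NEt (1.3 equiv), CH2Cl2, −78 to 0 °C; then 9, −78 to 0 °C; pH 7 buffer, MeOH, 30% H2O2, 0 °C
Reagents that add atoms: dibutylboron triflate, CCCCB(CCCC)OS(=O)(=O)C(F)(F)F (boron is present only in intermediates 10 and 11 and is removed in the oxidative work‑up)
Why: Bu2BOTf binds the imide carbonyl of 7 and i‑Pr2NEt removes an α‑proton to give the Z enolate 10, the geometry in which the aryloxy group avoids the oxazolidinone ring. Aldehyde 9 then coordinates to boron and the C2–C3 bond forms through a closed six‑membered chair transition state (Zimmerman–Traxler) with the aldehyde aryl group equatorial, giving the syn aldolate 11, from which buffered H2O2 releases 12. The closest known reaction type is the Evans syn aldol of α‑alkoxy‑ and α‑aryloxyacetyl oxazolidinones through dibutylboron enolates. No ring is closed in this step. The α‑stereocentre (later C3 of the target) is controlled by the benzyl group of the (4S) auxiliary: with the two imide carbonyls opposed in the boron‑bound transition state, the aldehyde reaches the enolate face away from that group. The carbinol stereocentre (later C2 of the target) is controlled by the Z enolate geometry acting through the chair. The step needs syn over anti and one enolate face over the other; a single enolate geometry, short B–O bonds and the absence of a second Lewis acid secure both, and the allyl group, aryl bromide and MOM acetal should be inert between −78 and 0 °C.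

Step 6
Reactants: 12 the syn aldol adduct
Product: 13 (1R,2R)‑2‑(4‑allyl‑2‑bromo‑6‑methoxyphenoxy)‑1‑[3,5‑dimethoxy‑4‑(methoxymethoxy)phenyl]propane‑1,3‑diol
Conditions: LiBH4 (2 equiv), MeOH (2 equiv), THF, 0 °C
Reagents that add atoms: none
Why: Reductive cleavage of an N‑acyl oxazolidinone: lithium‑assisted hydride attack at the exocyclic carbonyl releases the auxiliary and reduces the acyl carbon to CH2OH. Neither stereocentre is involved, and the aryl bromide and alkene are inert to borohydride.

Step 7
Reactants: 13 the 1,3‑diol
Product: 14 (2R,3R)‑2‑(4‑allyl‑2‑bromo‑6‑methoxyphenoxy)‑3‑[3,5‑dimethoxy‑4‑(methoxymethoxy)phenyl]‑3‑hydroxypropyl 4‑methylbenzenesulfonate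
Conditions: TsCl (1.1 equiv), pyridine, CH2Cl2, 0 °C
Reagents that add atoms: p‑toluenesulfonyl chloride, Cc1ccc(cc1)S(=O)(=O)Cl
Why: Selective sulfonylation of a primary alcohol in the presence of a more hindered secondary benzylic one. A limited amount of reagent and low temperature should keep the secondary hydroxyl free for the later ring closure.

Step 8
Reactants: 14 the primary tosylate
Product: 15 (1R,2R)‑2‑(4‑allyl‑2‑bromo‑6‑methoxyphenoxy)‑1‑[3,5‑dimethoxy‑4‑(methoxymethoxy)phenyl]propan‑1‑ol
Conditions: LiEt3BH (3 equiv), THF, 0 °C to rt; then H2O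
Reagents that add atoms: none
Why: SN2 displacement of a primary sulfonate by hydride; one equivalent of reagent is consumed by the free hydroxyl. Substitution occurs only at the CH2 carbon, so the adjacent stereocentre keeps its configuration, and the aryl bromide, alkene and acetal should be untouched at this temperature.

Step 9
Reactants: 15 the threo aryloxy alcohol
Product: 16 (2R,3R)‑7‑allyl‑2‑[3,5‑dimethoxy‑4‑(methoxymethoxy)phenyl]‑5‑methoxy‑3‑methyl‑2,3‑dihydro‑1,4‑benzodioxine
Conditions: CuI (10 mol%), 3,4,7,8‑tetramethyl‑1,10‑phenanthroline (20 mol%), Cs2CO3 (2 equiv), toluene, 110 °C, argon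
Reagents that add atoms: none
Why: Intramolecular Ullmann‑type etherification (copper‑catalysed coupling of an aliphatic alcohol with an aryl bromide): the copper alkoxide of the C2 hydroxyl activates the neighbouring C8a–Br bond and forms O1–C8a in a six‑membered ring. The C2–O bond is never broken, so both stereocentres are retained and the threo substrate gives the trans ring. The primary hydroxyl that could have closed a competing ring was removed in step 8.

Step 10
Reactants: 16 the MOM ether of the target
Product: 17 4‑[(2R,3R)‑7‑allyl‑5‑methoxy‑3‑methyl‑2,3‑dihydro‑1,4‑benzodioxin‑2‑yl]‑2,6‑dimethoxyphenol (target)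
Conditions: 3 M HCl (aq), MeOH, 40 °C
Reagents that add atoms: none
Why: Acid‑catalysed transacetalisation of the methoxymethyl ether to methanol, which frees the phenol. The aryl alkyl ether bonds of ring B are far less acid‑labile than the acetal, and any reversible ionisation at C2 would re‑close to the more stable trans ring because C3 is unaffected; the terminal alkene does not add HCl under these conditions.

## Compound list

1 | eugenol (4‑allyl‑2‑methoxyphenol) | C=CCc1ccc(O)c(OC)c1 | starting material
2 | 4‑allyl‑2‑bromo‑6‑methoxyphenol | C=CCc1cc(OC)c(O)c(Br)c1 | intermediate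
3 | bromoacetic acid | OC(=O)CBr | starting material
4 | 2‑(4‑allyl‑2‑bromo‑6‑methoxyphenoxy)acetic acid | C=CCc1cc(OC)c(OCC(=O)O)c(Br)c1 | intermediate
5 | (S)‑4‑benzyl‑2‑oxazolidinone | O=C1N[C@@H](Cc2ccccc2)CO1 | starting material
6 | 2‑(4‑allyl‑2‑bromo‑6‑methoxyphenoxy)acetic pivalic anhydride (not isolated) | C=CCc1cc(OC)c(OCC(=O)OC(=O)C(C)(C)C)c(Br)c1 | intermediate
7 | (4S)‑3‑[2‑(4‑allyl‑2‑bromo‑6‑methoxyphenoxy)acetyl]‑4‑benzyl‑1,3‑oxazolidin‑2‑one | C=CCc1cc(OC)c(OCC(=O)N2[C@@H](Cc3ccccc3)COC2=O)c(Br)c1 | intermediate
8 | syringaldehyde (4‑hydroxy‑3,5‑dimethoxybenzaldehyde) | COc1cc(C=O)cc(OC)c1O | starting material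
9 | 3,5‑dimethoxy‑4‑(methoxymethoxy)benzaldehyde | COCOc1c(OC)cc(C=O)cc1OC | intermediate
10 | (4S)‑3‑[(Z)‑2‑(4‑allyl‑2‑bromo‑6‑methoxyphenoxy)‑1‑(dibutylboryloxy)ethenyl]‑4‑benzyl‑1,3‑oxazolidin‑2‑one (not isolated) | C=CCc1cc(OC)c(O/C=C(/N2[C@@H](Cc3ccccc3)COC2=O)OB(CCCC)CCCC)c(Br)c1 | intermediate
11 | O‑dibutylboryl derivative of 12 (boron aldolate, not isolated) | C=CCc1cc(OC)c(O[C@H](C(=O)N2[C@@H](Cc3ccccc3)COC2=O)[C@H](OB(CCCC)CCCC)c2cc(OC)c(OCOC)c(OC)c2)c(Br)c1 | intermediate
12 | (4S)‑3‑[(2S,3R)‑2‑(4‑allyl‑2‑bromo‑6‑methoxyphenoxy)‑3‑[3,5‑dimethoxy‑4‑(methoxymethoxy)phenyl]‑3‑hydroxypropanoyl]‑4‑benzyl‑1,3‑oxazolidin‑2‑one | C=CCc1cc(OC)c(O[C@H](C(=O)N2[C@@H](Cc3ccccc3)COC2=O)[C@H](O)c2cc(OC)c(OCOC)c(OC)c2)c(Br)c1 | intermediate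
13 | (1R,2R)‑2‑(4‑allyl‑2‑bromo‑6‑methoxyphenoxy)‑1‑[3,5‑dimethoxy‑4‑(methoxymethoxy)phenyl]propane‑1,3‑diol | C=CCc1cc(OC)c(O[C@H](CO)[C@H](O)c2cc(OC)c(OCOC)c(OC)c2)c(Br)c1 | intermediate
14 | (2R,3R)‑2‑(4‑allyl‑2‑bromo‑6‑methoxyphenoxy)‑3‑[3,5‑dimethoxy‑4‑(methoxymethoxy)phenyl]‑3‑hydroxypropyl 4‑methylbenzenesulfonate | C=CCc1cc(OC)c(O[C@H](COS(=O)(=O)c2ccc(C)cc2)[C@H](O)c2cc(OC)c(OCOC)c(OC)c2)c(Br)c1 | intermediate
15 | (1R,2R)‑2‑(4‑allyl‑2‑bromo‑6‑methoxyphenoxy)‑1‑[3,5‑dimethoxy‑4‑(methoxymethoxy)phenyl]propan‑1‑ol | C=CCc1cc(OC)c(O[C@H](C)[C@H](O)c2cc(OC)c(OCOC)c(OC)c2)c(Br)c1 | intermediate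
16 | (2R,3R)‑7‑allyl‑2‑[3,5‑dimethoxy‑4‑(methoxymethoxy)phenyl]‑5‑methoxy‑3‑methyl‑2,3‑dihydro‑1,4‑benzodioxine | C=CCc1cc(OC)c2c(c1)O[C@H](c1cc(OC)c(OCOC)c(OC)c1)[C@@H](C)O2 | intermediate
17 | 4‑[(2R,3R)‑7‑allyl‑5‑methoxy‑3‑methyl‑2,3‑dihydro‑1,4‑benzodioxin‑2‑yl]‑2,6‑dimethoxyphenol | C=CCc1cc(OC)c2c(c1)O[C@H](c1cc(OC)c(O)c(OC)c1)[C@@H](C)O2 | target

## Step count and least certain steps

Total step count: 10. Longest linear sequence: 9 steps (steps 1, 2, 3, 5, 6, 7, 8, 9, 10 from 1); step 4 is a one‑step branch.

**Step 5 (key step).** The bulky 2,6‑disubstituted aryloxy group and the electron‑rich, weakly electrophilic aldehyde may slow the addition. That invites incomplete conversion, erosion of facial or syn selectivity through a less ordered transition state, and retro‑aldol cleavage of the electron‑rich benzylic aldolate during work‑up. Fallback: take C3 from the chiral pool and form the C2–aryl bond instead of the C2–C3 bond. It sets out from 2 and returns at 15, bypassing steps 2 to 8.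
- A Mitsunobu reaction of 2 with ethyl (S)‑lactate (PPh3, DIAD, THF) should give, with inversion, ethyl (2R)‑2‑(4‑allyl‑2‑bromo‑6‑methoxyphenoxy)propanoate F1.
- Treatment with N,O‑dimethylhydroxylamine hydrochloride and i‑PrMgCl at −20 °C should give the Weinreb amide (2R)‑2‑(4‑allyl‑2‑bromo‑6‑methoxyphenoxy)‑N‑methoxy‑N‑methylpropanamide F2.
- 4‑Bromo‑2,6‑dimethoxyphenol is protected with MOMCl and i‑Pr2NEt as 5‑bromo‑1,3‑dimethoxy‑2‑(methoxymethoxy)benzene F3 and converted with Mg in THF into [3,5‑dimethoxy‑4‑(methoxymethoxy)phenyl]magnesium bromide F4.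
- F4 should add once to F2 to give the ketone (2R)‑2‑(4‑allyl‑2‑bromo‑6‑methoxyphenoxy)‑1‑[3,5‑dimethoxy‑4‑(methoxymethoxy)phenyl]propan‑1‑one F5.
- Reduction with K[(s‑Bu)3BH] in THF at −78 °C under Felkin–Anh control (aryloxy group anti to the incoming hydride) should give the threo alcohol 15.

**Step 9.** Activation of the hindered, electron‑rich C–Br bond may be slow. Hydrodebromination, oxidation of the benzylic alcohol, or base‑induced migration of the allyl double bond could then compete with ring closure. Fallback: turn the bromide into a phenol and close ring B at C2 under thermodynamic control. It sets out from 15 and returns at 17.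
- Miyaura borylation (Pd(dppf)Cl2, bis(pinacolato)diboron, KOAc, dioxane, 80 °C) should give (1R,2R)‑2‑[4‑allyl‑2‑methoxy‑6‑(4,4,5,5‑tetramethyl‑1,3,2‑dioxaborolan‑2‑yl)phenoxy]‑1‑[3,5‑dimethoxy‑4‑(methoxymethoxy)phenyl]propan‑1‑ol F6.
- Oxidation with NaBO3 in THF–water should give 5‑allyl‑2‑{(1R,2R)‑1‑[3,5‑dimethoxy‑4‑(methoxymethoxy)phenyl]‑1‑hydroxypropan‑2‑yl}oxy‑3‑methoxyphenol F7.
- HCl in MeOH should remove the MOM group and ionise the benzylic alcohol; the ring A phenol captures the cation reversibly, and the ring settles in the more stable trans arrangement with C3 unchanged, giving 17.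

**Step 8.** Hydride may attack at sulfur instead of at the β‑branched, β‑oxygenated CH2 carbon, returning the diol. Alternatively the lithium alkoxide of the neighbouring hydroxyl may displace the sulfonate to close an oxetane. Fallback: replace the polar substitution by a radical reduction. It sets out from 14 and returns at 15.
- Finkelstein exchange (NaI, acetone, reflux) should give (1R,2S)‑2‑(4‑allyl‑2‑bromo‑6‑methoxyphenoxy)‑1‑[3,5‑dimethoxy‑4‑(methoxymethoxy)phenyl]‑3‑iodopropan‑1‑ol F8 under neutral conditions.
- Bu3SnH with AIBN in toluene at 80 °C should reduce the C–I bond, which is far more reactive towards tin radicals than the aryl C–Br bond, to the methyl group of 15.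

**Step 1.** Electrophilic bromine may add to the terminal alkene or brominate the ring twice, lowering chemoselectivity. Fallback: accept alkene bromination and reverse it. It sets out from 1 and returns at 2.
- Br2 (2 equiv) in CH2Cl2 at 0 °C should give 2‑bromo‑4‑(2,3‑dibromopropyl)‑6‑methoxyphenol F9 (racemic at the side chain).
- Zn dust in AcOH–EtOH should eliminate the vicinal dibromide reductively, restoring the allyl group while leaving the aryl bromide, to give 2.

## Further compounds

F1 | step 5 | ethyl (2R)‑2‑(4‑allyl‑2‑bromo‑6‑methoxyphenoxy)propanoate | C=CCc1cc(OC)c(O[C@H](C)C(=O)OCC)c(Br)c1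
F2 | step 5 | (2R)‑2‑(4‑allyl‑2‑bromo‑6‑methoxyphenoxy)‑N‑methoxy‑N‑methylpropanamide | C=CCc1cc(OC)c(O[C@H](C)C(=O)N(C)OC)c(Br)c1
F3 | step 5 | 5‑bromo‑1,3‑dimethoxy‑2‑(methoxymethoxy)benzene | COCOc1c(OC)cc(Br)cc1OC
F4 | step 5 | [3,5‑dimethoxy‑4‑(methoxymethoxy)phenyl]magnesium bromide | COCOc1c(OC)cc([Mg]Br)cc1OC
F5 | step 5 | (2R)‑2‑(4‑allyl‑2‑bromo‑6‑methoxyphenoxy)‑1‑[3,5‑dimethoxy‑4‑(methoxymethoxy)phenyl]propan‑1‑one | C=CCc1cc(OC)c(O[C@H](C)C(=O)c2cc(OC)c(OCOC)c(OC)c2)c(Br)c1
F6 | step 9 | (1R,2R)‑2‑[4‑allyl‑2‑methoxy‑6‑(4,4,5,5‑tetramethyl‑1,3,2‑dioxaborolan‑2‑yl)phenoxy]‑1‑[3,5‑dimethoxy‑4‑(methoxymethoxy)phenyl]propan‑1‑ol | C=CCc1cc(OC)c(O[C@H](C)[C@H](O)c2cc(OC)c(OCOC)c(OC)c2)c(B2OC(C)(C)C(C)(C)O2)c1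
F7 | step 9 | 5‑allyl‑2‑{(1R,2R)‑1‑[3,5‑dimethoxy‑4‑(methoxymethoxy)phenyl]‑1‑hydroxypropan‑2‑yl}oxy‑3‑methoxyphenol | C=CCc1cc(OC)c(O[C@H](C)[C@H](O)c2cc(OC)c(OCOC)c(OC)c2)c(O)c1
F8 | step 8 | (1R,2S)‑2‑(4‑allyl‑2‑bromo‑6‑methoxyphenoxy)‑1‑[3,5‑dimethoxy‑4‑(methoxymethoxy)phenyl]‑3‑iodopropan‑1‑ol | C=CCc1cc(OC)c(O[C@H](CI)[C@H](O)c2cc(OC)c(OCOC)c(OC)c2)c(Br)c1
F9 | step 1 | 2‑bromo‑4‑(2,3‑dibromopropyl)‑6‑methoxyphenol | BrCC(Br)Cc1cc(OC)c(O)c(Br)c1
A1 | alternative 1 | 3‑bromo‑6‑diazo‑5‑methoxycyclohexa‑2,4‑dien‑1‑one | O=C1C=C(Br)C=C(OC)C1=[N+]=[N-]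
A2 | alternative 1 | 2,6‑dimethoxy‑4‑[(2S,3R)‑3‑methyloxiran‑2‑yl]phenyl pivalate (cis‑epoxide) | C[C@H]1O[C@H]1c1cc(OC)c(OC(=O)C(C)(C)C)c(OC)c1
A3 | alternative 1 | 4‑[(2R,3R)‑7‑bromo‑5‑methoxy‑3‑methyl‑2,3‑dihydro‑1,4‑benzodioxin‑2‑yl]‑2,6‑dimethoxyphenyl pivalate | COc1cc(Br)cc2O[C@H](c3cc(OC)c(OC(=O)C(C)(C)C)c(OC)c3)[C@@H](C)Oc12
A4 | alternative 2 | 7‑bromo‑2‑[3,5‑dimethoxy‑4‑(triisopropylsilyloxy)phenyl]‑5‑methoxy‑3‑methyl‑1,4‑benzodioxine | COc1cc(Br)cc2OC(c3cc(OC)c(O[Si](C(C)C)(C(C)C)C(C)C)c(OC)c3)=C(C)Oc12
A5 | alternative 2 | (2S,3R)‑cis‑7‑bromo‑2‑[3,5‑dimethoxy‑4‑(triisopropylsilyloxy)phenyl]‑5‑methoxy‑3‑methyl‑2,3‑dihydro‑1,4‑benzodioxine | COc1cc(Br)cc2O[C@@H](c3cc(OC)c(O[Si](C(C)C)(C(C)C)C(C)C)c(OC)c3)[C@@H](C)Oc12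
A6 | alternative 3 | (1R,2R)‑2‑(4‑allyl‑5‑bromo‑2‑methoxyphenoxy)‑1‑[3,5‑dimethoxy‑4‑(triisopropylsilyloxy)phenyl]propan‑1‑ol | C=CCc1cc(OC)c(O[C@H](C)[C@H](O)c2cc(OC)c(O[Si](C(C)C)(C(C)C)C(C)C)c(OC)c2)cc1Br
A7 | alternative 3 | (2R,3R)‑7‑allyl‑2‑[3,5‑dimethoxy‑4‑(triisopropylsilyloxy)phenyl]‑5‑methoxy‑3‑methyl‑2,3‑dihydro‑1,4‑benzodioxine | C=CCc1cc(OC)c2c(c1)O[C@H](c1cc(OC)c(O[Si](C(C)C)(C(C)C)C(C)C)c(OC)c1)[C@@H](C)O2
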